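**Plan**

1. Numbering (germacrane): C1 is the enol-ether carbon of the furanone, C3 its ketone, C4 the methyl-bearing quaternary carbon (ring O bridges C1 and C4), C6 the lactone O–CH, C8 the methacrylate carbinol, C9 the free carbinol, C10 bears the methylene C14, and C11(=C13H2)–C12 is the lactone acrylate. The unit C14=C10–C9(O), flanked by the sp2 carbon C1 and the carbinol C8, is an alkoxyallene inserted between a C1 alkenyl iodide and a C8 aldehyde; the furanone ring and the cis-fused lactone ring hold these two ends on one short tether.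
2. Retrosynthesis: cut the C8–O acyl bond; cut C8–C9 and C1–C10 together (opens the ten-membered ring) to iodofuranone lactone aldehyde 22 and PMB-oxyallene 26; cut the lactone C–O and C6–C7 bonds (Barbier) to aldehyde 14 and bromide 18; cut C1–I and the furanone O–C1 bond back to hydroxy ynone 8.
3. Forward order: furanone ring (steps 1–5), C1 iodide (6), C6 aldehyde (7), lactone ring (10), C8 aldehyde (11), ten-membered ring (14), methacrylate and PMB removal (15, 16).
4. Stereochemistry: C4 comes from (S)-lactic acid by self-regeneration of stereocentres. C6 and C7 come from a chair Barbier transition state whose face is chosen by a sacrificial dioxolane centre from (S)-glyceraldehyde acetonide, later cleaved to the C8 aldehyde. C8 and C9 are set in the key step (anti, from the (E)-alkoxyallylindium; C8 face from C7).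

Key step: step 14

Remark: compounds 7, 15 and the TMPZnCl·LiCl solution are taken as purchased reagents. The CIP label of C7 changes between S and R along the route only because the ranking of its neighbours C6 and C8 changes; its geometry does not.

**Step 1**
Reactants: 1 (S)-lactic acid; 2 pivalaldehyde
Product: 3 (2S,5S)-2-tert-butyl-5-methyl-1,3-dioxolan-4-one (cis)
Conditions: TsOH·H2O (cat.), H2SO4 (cat.), pentane, reflux, Dean–Stark; recrystallisation from pentane/Et2O at −78 °C
Reagents that add atoms: none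
Why: Acid-catalysed acetalisation with azeotropic removal of water, in which the cis acetal is the favoured and crystalline isomer, so the lactate centre fixes the acetal carbon.

**Step 2**
Reactants: 3 (2S,5S)-2-tert-butyl-5-methyl-1,3-dioxolan-4-one; 4 allyl bromide
Product: 5 (2S,5R)-2-tert-butyl-5-methyl-5-(prop-2-en-1-yl)-1,3-dioxolan-4-one
Conditions: LiN(iPr)2 (LDA), THF, −78 °C; then 4, −78 → −30 °C
Reagents that add atoms: none
Why: Enolate alkylation by self-regeneration of stereocentres: the planar lithium enolate is shielded by the tert-butyl group, allyl bromide enters trans to it, and the quaternary centre (the future C4, R) is set by the acetal carbon.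

**Step 3**
Reactants: 5 (2S,5R)-2-tert-butyl-5-methyl-5-(prop-2-en-1-yl)-1,3-dioxolan-4-one
Product: 6 (2R)-2-hydroxy-N-methoxy-N,2-dimethylpent-4-enamide
Conditions: MeNH(OMe)·HCl, iPrMgCl, THF, −20 → 0 °C
Reagents that add atoms: N,O-dimethylhydroxylamine hydrochloride, CNOC.Cl
Why: Weinreb amide formation by aminolysis of the acylal lactone with the chloromagnesium amide, the released hemiacetal alkoxide collapsing with loss of pivalaldehyde while the quaternary centre is untouched.

**Step 4**
Reactants: 6 (2R)-2-hydroxy-N-methoxy-N,2-dimethylpent-4-enamide; 7 ethynylmagnesium bromide (HC≡CMgBr)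
Product: 8 (4R)-4-hydroxy-4-methylhept-6-en-1-yn-3-one
Conditions: 7 (3 equiv), THF, 0 °C; quench into cold aq. NaHSO4
Reagents that add atoms: none
Why: Weinreb ketone synthesis, in which the chelated tetrahedral magnesium adduct survives until the cold acidic quench, so only one alkynyl group adds and the tertiary alkoxide merely consumes one extra equivalent of Grignard reagent.

**Step 5**
Reactants: 8 (4R)-4-hydroxy-4-methylhept-6-en-1-yn-3-one
Product: 10 (2R)-2-methyl-2-(prop-2-en-1-yl)furan-3(2H)-one, via diethylamino enone 9 (not isolated)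
Conditions: Et2NH, EtOH, 0 °C → rt; then AcOH/H2O, rt
Reagents that add atoms: none
Why: Amine-mediated cycloisomerisation of an α'-hydroxy ynone: conjugate addition of diethylamine gives enaminone 9, whose tertiary hydroxyl adds 5-exo-trig and expels the amine on acidification (addition–elimination) to close the 3(2H)-furanone.

**Step 6**
Reactants: 10 (2R)-2-methyl-2-(prop-2-en-1-yl)furan-3(2H)-one
Product: 12 (2R)-5-iodo-2-methyl-2-(prop-2-en-1-yl)furan-3(2H)-one, via furanonylzinc chloride 11 (not isolated)
Conditions: TMPZnCl·LiCl (1.2 equiv), THF, 25 °C; then I2, 0 °C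
Reagents that add atoms: iodine, II (the ZnCl of 11 comes from TMPZnCl·LiCl, CC1(C)CCCC(C)(C)N1[Zn]Cl.[Li+].[Cl-])
Why: Deprotonative zincation of the C–H bond next to the ring oxygen of a cyclic vinylogous ester (as practised on chromones and 4-pyranones) followed by iodinolysis; the quaternary C4 leaves no enolisable position and the mild zinc amide spares the allyl group.

**Step 7**
Reactants: 12 (2R)-5-iodo-2-methyl-2-(prop-2-en-1-yl)furan-3(2H)-one
Product: 14 2-[(2R)-5-iodo-2-methyl-3-oxo-2,3-dihydrofuran-2-yl]acetaldehyde, via vicinal diol 13 (not isolated)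
Conditions: OsO4 (cat.), NaIO4, 2,6-lutidine, 1,4-dioxane/H2O, rt; crude aldehyde used at once
Reagents that add atoms: osmium tetroxide, O=[Os](=O)(=O)=O (oxygen carrier, re-formed by sodium periodate, [Na+].[O-][I](=O)(=O)=O)
Why: Lemieux–Johnson oxidation, in which OsO4 should dihydroxylate the monosubstituted alkene faster than the push–pull iodoenone and NaIO4 cleaves diol 13 in the same pot, the lutidine buffer keeping the β-oxy aldehyde from eliminating.

**Step 8**
Reactants: 15 (4S)-2,2-dimethyl-1,3-dioxolane-4-carbaldehyde; 16 methyl acrylate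
Product: 17 methyl 2-{[(4S)-2,2-dimethyl-1,3-dioxolan-4-yl](hydroxy)methyl}prop-2-enoate (both carbinol epimers)
Conditions: DABCO, 1,4-dioxane/H2O, rt
Reagents that add atoms: none
Why: Morita–Baylis–Hillman reaction of an activated α-alkoxy aldehyde; the new carbinol centre is formed without control and is erased in the next step, while the dioxolane centre is kept.

**Step 9**
Reactants: 17 methyl 2-{[(4S)-2,2-dimethyl-1,3-dioxolan-4-yl](hydroxy)methyl}prop-2-enoate
Product: 18 methyl (2Z)-2-(bromomethyl)-3-[(4R)-2,2-dimethyl-1,3-dioxolan-4-yl]prop-2-enoate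
Conditions: NBS, Me2S, CH2Cl2, 0 °C → rt
Reagents that add atoms: N-bromosuccinimide, O=C1CCC(=O)N1Br
Why: Corey–Kim-type bromination of a Baylis–Hillman alcohol with allylic transposition (SN2'), which gives the thermodynamically preferred (Z)-2-(bromomethyl)enoate under neutral conditions that keep the acetonide.

**Step 10**
Reactants: 14 2-[(2R)-5-iodo-2-methyl-3-oxo-2,3-dihydrofuran-2-yl]acetaldehyde; 18 methyl (2Z)-2-(bromomethyl)-3-[(4R)-2,2-dimethyl-1,3-dioxolan-4-yl]prop-2-enoate
Product: 20 (4S,5S)-4-[(4R)-2,2-dimethyl-1,3-dioxolan-4-yl]-5-{[(2R)-5-iodo-2-methyl-3-oxo-2,3-dihydrofuran-2-yl]methyl}-3-methylideneoxolan-2-one (cis-lactone), via hydroxy ester 19 (not isolated)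
Conditions: indium powder, THF/H2O, rt; then PPTS (cat.), toluene, 60 °C
Reagents that add atoms: none
Why: Indium Barbier allylation followed by lactonisation: the (Z)-allylindium reacts through its γ-carbon in a chair transition state (syn adduct, hence cis-lactone), and with the dioxolane C–H held in the allyl plane by A(1,3) strain the aldehyde should add anti to the dioxolane C–O bond, which fixes C7 and with it C6 as S irrespective of the remote C4 centre.

**Step 11**
Reactants: 20 (4S,5S)-4-[(4R)-2,2-dimethyl-1,3-dioxolan-4-yl]-5-{[(2R)-5-iodo-2-methyl-3-oxo-2,3-dihydrofuran-2-yl]methyl}-3-methylideneoxolan-2-one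
Product: 22 (2S,3S)-2-{[(2R)-5-iodo-2-methyl-3-oxo-2,3-dihydrofuran-2-yl]methyl}-4-methylidene-5-oxooxolane-3-carbaldehyde (cis-lactone C8 aldehyde), via vicinal diol 21 (not isolated)
Conditions: H5IO6, EtOAc, 0 °C → rt; neutral work-up, used at once
Reagents that add atoms: none
Why: One-pot acetonide hydrolysis and glycol cleavage with periodic acid, which destroys the sacrificial C8 centre and releases the aldehyde without base, so the C7 centre next to it should not epimerise or slip into conjugation.

**Step 12**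
Reactants: 23 4-methoxybenzyl alcohol; 24 propargyl bromide
Product: 25 1-methoxy-4-[(prop-2-yn-1-yloxy)methyl]benzene
Conditions: NaH, THF, 0 °C; then 24, Bu4NI (cat.), rt
Reagents that add atoms: none
Why: Williamson ether synthesis between a benzylic alkoxide and a primary propargylic bromide.

**Step 13**
Reactants: 25 1-methoxy-4-[(prop-2-yn-1-yloxy)methyl]benzene
Product: 26 1-methoxy-4-[(propa-1,2-dien-1-yloxy)methyl]benzene (PMB-oxyallene)
Conditions: KOtBu (cat.), THF, rt
Reagents that add atoms: none
Why: Base-catalysed prototropic isomerisation of a propargyl ether to the allenyl ether, the standard preparation of alkoxyallenes.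

**Step 14**
Reactants: 22 (2S,3S)-2-{[(2R)-5-iodo-2-methyl-3-oxo-2,3-dihydrofuran-2-yl]methyl}-4-methylidene-5-oxooxolane-3-carbaldehyde; 26 1-methoxy-4-[(propa-1,2-dien-1-yloxy)methyl]benzene
Product: 30 (4R,6S,7R,8R,9S)-1,4-epoxy-8-hydroxy-9-[(4-methoxyphenyl)methoxy]-3-oxogermacra-1,10(14),11(13)-trien-12,6-olide, via alkenylpalladium iodide 27 (not isolated), via allylpalladium iodide 28 (not isolated), via allylindium diiodide 29 (not isolated)
Conditions: Pd(PPh3)4 (10 mol %), indium powder (2 equiv), 26 (5 equiv), DMF, 45 °C; 22 added by syringe pump to a final 2 mM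
Reagents that add atoms: none
Why: Proposed new method: zerovalent palladium inserts into the C1–I bond of 22 to give 27, which carbopalladates the central carbon of 26 (C1–C10) to the 1-alkoxyallylpalladium 28; indium metal reduces 28 to the allylindium 29 with the metal on C14, and 29 adds through its γ-carbon C9 to the tethered C8 aldehyde in a six-membered cyclic transition state while palladium returns to the zerovalent state. The closest known reactions are the palladium-catalysed, indium-mediated three-component coupling of aryl or alkenyl iodides with allenes and aldehydes and the anti-selective addition of γ-alkoxyallylindium reagents to aldehydes; neither has been run with an alkoxyallene in a ring-closing sense. The ten-membered carbocycle closes in the allylation event by C8–C9 bond formation, the tether running from the central allyl carbon C10 through the furanone and the cis-lactone to the aldehyde, so the C10=C14 methylene ends up exocyclic. C9 is set relative to C8 by the (E)-enol ether geometry of 29 in the chair-like Zimmerman–Traxler arrangement (anti diol monoether), and the C8 face by the adjacent C7 centre in a Felkin–Anh arrangement with C6 anti to the incoming C9 and the C7 hydrogen flanking the trajectory, which the forming ring can accommodate. The step needs allene insertion to outrun Heck reaction and premature reduction of 27 (excess 26, hindered 1,1-disubstituted acrylate), γ-regioselectivity (indium on the unsubstituted terminus C14) and ring closure over oligomerisation (slow addition at high dilution).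

**Step 15**
Reactants: 30 (4R,6S,7R,8R,9S)-1,4-epoxy-8-hydroxy-9-[(4-methoxyphenyl)methoxy]-3-oxogermacra-1,10(14),11(13)-trien-12,6-olide; 31 methacrylic anhydride
Product: 32 (4R,6S,7S,8R,9S)-1,4-epoxy-9-[(4-methoxyphenyl)methoxy]-8-[(2-methylprop-2-enoyl)oxy]-3-oxogermacra-1,10(14),11(13)-trien-12,6-olide
Conditions: 31, Et3N, DMAP (cat.), CH2Cl2, 0 °C → rt
Reagents that add atoms: none
Why: DMAP-catalysed (Steglich-type) acylation of the only free hydroxyl, under a mild amine base at low temperature so that the C8 oxygen should not relactonise onto C12.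

**Step 16**
Reactants: 32 (4R,6S,7S,8R,9S)-1,4-epoxy-9-[(4-methoxyphenyl)methoxy]-8-[(2-methylprop-2-enoyl)oxy]-3-oxogermacra-1,10(14),11(13)-trien-12,6-olide
Product: 33 (4R,6S,7S,8R,9S)-1,4-epoxy-9-hydroxy-8-[(2-methylprop-2-enoyl)oxy]-3-oxogermacra-1,10(14),11(13)-trien-12,6-olide (CNP0142847.2)
Conditions: DDQ, CH2Cl2/pH 7 phosphate buffer, 0 °C → rt
Reagents that add atoms: none
Why: Oxidative cleavage of the 4-methoxybenzyl ether with DDQ (hydride abstraction, hydrolysis of the oxocarbenium ion) under buffered conditions that should leave the methacrylate, the α-methylene lactone and the dienone untouched.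

**Compound list**

1 | (S)-lactic acid | C[C@H](O)C(=O)O | starting material
2 | pivalaldehyde | CC(C)(C)C=O | starting material
3 | (2S,5S)-2-tert-butyl-5-methyl-1,3-dioxolan-4-one | C[C@@H]1O[C@H](C(C)(C)C)OC1=O | intermediate
4 | allyl bromide | C=CCBr | starting material
5 | (2S,5R)-2-tert-butyl-5-methyl-5-(prop-2-en-1-yl)-1,3-dioxolan-4-one | C[C@]1(CC=C)O[C@H](C(C)(C)C)OC1=O | intermediate
6 | (2R)-2-hydroxy-N-methoxy-N,2-dimethylpent-4-enamide | C=CC[C@@](C)(O)C(=O)N(C)OC | intermediate
7 | ethynylmagnesium bromide | C#C[Mg]Br | starting material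
8 | (4R)-4-hydroxy-4-methylhept-6-en-1-yn-3-one | C=CC[C@@](C)(O)C(=O)C#C | intermediate
9 | (1E,4R)-1-(diethylamino)-4-hydroxy-4-methylhepta-1,6-dien-3-one | C=CC[C@@](C)(O)C(=O)/C=C/N(CC)CC | intermediate
10 | (2R)-2-methyl-2-(prop-2-en-1-yl)furan-3(2H)-one | C=CC[C@@]1(C)OC=CC1=O | intermediate
11 | chloro[(5R)-5-methyl-4-oxo-5-(prop-2-en-1-yl)-4,5-dihydrofuran-2-yl]zinc (LiCl not drawn) | C=CC[C@@]1(C)OC([Zn]Cl)=CC1=O | intermediate
12 | (2R)-5-iodo-2-methyl-2-(prop-2-en-1-yl)furan-3(2H)-one | C=CC[C@@]1(C)OC(I)=CC1=O | intermediate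
13 | (2R)-2-(2,3-dihydroxypropyl)-5-iodo-2-methylfuran-3(2H)-one (both carbinol epimers) | OCC(O)C[C@@]1(C)OC(I)=CC1=O | intermediate
14 | 2-[(2R)-5-iodo-2-methyl-3-oxo-2,3-dihydrofuran-2-yl]acetaldehyde | O=CC[C@@]1(C)OC(I)=CC1=O | intermediate
15 | (4S)-2,2-dimethyl-1,3-dioxolane-4-carbaldehyde | CC1(C)OC[C@@H](C=O)O1 | starting material
16 | methyl acrylate | C=CC(=O)OC | starting material
17 | methyl 2-{[(4S)-2,2-dimethyl-1,3-dioxolan-4-yl](hydroxy)methyl}prop-2-enoate (both carbinol epimers) | C=C(C(=O)OC)C(O)[C@@H]1COC(C)(C)O1 | intermediate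
18 | methyl (2Z)-2-(bromomethyl)-3-[(4R)-2,2-dimethyl-1,3-dioxolan-4-yl]prop-2-enoate | COC(=O)/C(CBr)=C/[C@@H]1COC(C)(C)O1 | intermediate
19 | methyl (3S,4S)-3-[(4R)-2,2-dimethyl-1,3-dioxolan-4-yl]-4-hydroxy-5-[(2R)-5-iodo-2-methyl-3-oxo-2,3-dihydrofuran-2-yl]-2-methylidenepentanoate | COC(=O)C(=C)[C@H]([C@@H]1COC(C)(C)O1)[C@@H](O)C[C@@]1(C)OC(I)=CC1=O | intermediate
20 | (4S,5S)-4-[(4R)-2,2-dimethyl-1,3-dioxolan-4-yl]-5-{[(2R)-5-iodo-2-methyl-3-oxo-2,3-dihydrofuran-2-yl]methyl}-3-methylideneoxolan-2-one | CC1(C)OC[C@H](O1)[C@H]1C(=C)C(=O)O[C@H]1C[C@@]1(C)OC(I)=CC1=O | intermediate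
21 | (4R,5S)-4-[(1R)-1,2-dihydroxyethyl]-5-{[(2R)-5-iodo-2-methyl-3-oxo-2,3-dihydrofuran-2-yl]methyl}-3-methylideneoxolan-2-one | OC[C@H](O)[C@H]1C(=C)C(=O)O[C@H]1C[C@@]1(C)OC(I)=CC1=O | intermediate
22 | (2S,3S)-2-{[(2R)-5-iodo-2-methyl-3-oxo-2,3-dihydrofuran-2-yl]methyl}-4-methylidene-5-oxooxolane-3-carbaldehyde | O=C[C@H]1C(=C)C(=O)O[C@H]1C[C@@]1(C)OC(I)=CC1=O | intermediate
23 | 4-methoxybenzyl alcohol | COc1ccc(CO)cc1 | starting material
24 | propargyl bromide | C#CCBr | starting material
25 | 1-methoxy-4-[(prop-2-yn-1-yloxy)methyl]benzene | COc1ccc(COCC#C)cc1 | intermediate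
26 | 1-methoxy-4-[(propa-1,2-dien-1-yloxy)methyl]benzene | C=C=COCc1ccc(OC)cc1 | intermediate
27 | alkenylpalladium iodide from 22, palladium on C1 (PPh3 ligands not drawn) | O=C[C@H]1C(=C)C(=O)O[C@H]1C[C@@]1(C)OC(=CC1=O)[Pd]I | intermediate
28 | 1-alkoxy-2-furanonyl allylpalladium iodide, drawn as its C14-bound sigma form (PPh3 not drawn) | O=C[C@H]1C(=C)C(=O)O[C@H]1C[C@@]1(C)OC(=CC1=O)C(C[Pd]I)=COCc1ccc(OC)cc1 | intermediate
29 | (E)-allylindium diiodide, indium on C14, PMB enol ether at C9 | O=C[C@H]1C(=C)C(=O)O[C@H]1C[C@@]1(C)OC(=CC1=O)/C(C[In](I)I)=C\OCc1ccc(OC)cc1 | intermediate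
30 | (4R,6S,7R,8R,9S)-1,4-epoxy-8-hydroxy-9-[(4-methoxyphenyl)methoxy]-3-oxogermacra-1,10(14),11(13)-trien-12,6-olide | O[C@@H]1[C@H]2C(=C)C(=O)O[C@H]2C[C@@]2(C)OC(=CC2=O)C(=C)[C@@H]1OCc1ccc(OC)cc1 | intermediate
31 | methacrylic anhydride | CC(=C)C(=O)OC(=O)C(C)=C | starting material
32 | (4R,6S,7S,8R,9S)-1,4-epoxy-9-[(4-methoxyphenyl)methoxy]-8-[(2-methylprop-2-enoyl)oxy]-3-oxogermacra-1,10(14),11(13)-trien-12,6-olide | C=C(C)C(=O)O[C@@H]1[C@H]2C(=C)C(=O)O[C@H]2C[C@@]2(C)OC(=CC2=O)C(=C)[C@@H]1OCc1ccc(OC)cc1 | intermediate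
33 | (4R,6S,7S,8R,9S)-1,4-epoxy-9-hydroxy-8-[(2-methylprop-2-enoyl)oxy]-3-oxogermacra-1,10(14),11(13)-trien-12,6-olide (CNP0142847.2) | C=C(C)C(=O)O[C@@H]1[C@H]2C(=C)C(=O)O[C@H]2C[C@@]2(C)OC(=CC2=O)C(=C)[C@@H]1O | target

**Step count**

Total: 16 steps. Longest linear sequence: 12 steps (1–7, 10, 11, 14, 15, 16).

**Steps most likely to fail**

Step 14. The alkenylpalladium 27 may be reduced before the allene inserts, the allylindium may add to the aldehyde of a second molecule (oligomers), attack may occur through C14, or the C8 face may be poorly differentiated.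

Step 6. The zinc amide may metalate the carbon next to the ketone instead of C1, or the metalated vinylogous ester may fragment before it meets iodine. The fallback sets out from 10 and returns at 12. Furanone 10 would be lithiated with lithium 2,2,6,6-tetramethylpiperidide at −78 °C in the presence of B(OiPr)3, so that the anion is trapped as it forms. Exchange with pinacol would give the boronate (2R)-2-methyl-2-(prop-2-en-1-yl)-5-(4,4,5,5-tetramethyl-1,3,2-dioxaborolan-2-yl)furan-3(2H)-one F1, and ipso-iodination with N-iodosuccinimide in MeCN would give 12.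

Step 10. The dioxolane centre may steer the aldehyde to the other face of the allylindium (addition syn instead of anti to the C–O bond), which would give the enantiomeric C6/C7 pair next to the fixed C4 centre. The fallback takes the controlling centre from the opposite chiral-pool series; it sets out from 14 and 16 and returns at 22. (4R)-2,2-Dimethyl-1,3-dioxolane-4-carbaldehyde and 16 would give the Baylis–Hillman alcohol methyl 2-{[(4R)-2,2-dimethyl-1,3-dioxolan-4-yl](hydroxy)methyl}prop-2-enoate F2, and NBS/Me2S would give the bromide methyl (2Z)-2-(bromomethyl)-3-[(4S)-2,2-dimethyl-1,3-dioxolan-4-yl]prop-2-enoate F3. Indium Barbier reaction of F3 with 14 would give the C8-epimeric hydroxy ester F4 and, after lactonisation, the C8-epimeric cis-lactone acetonide F5. Because C8 loses its stereocentre, periodic acid would take F5 through the C8-epimeric diol F6 to the same aldehyde 22.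

**Further compounds**

F1 | step 6 | (2R)-2-methyl-2-(prop-2-en-1-yl)-5-(4,4,5,5-tetramethyl-1,3,2-dioxaborolan-2-yl)furan-3(2H)-one | C=CC[C@@]1(C)OC(B2OC(C)(C)C(C)(C)O2)=CC1=O
F2 | step 10 | methyl 2-{[(4R)-2,2-dimethyl-1,3-dioxolan-4-yl](hydroxy)methyl}prop-2-enoate | C=C(C(=O)OC)C(O)[C@H]1COC(C)(C)O1
F3 | step 10 | methyl (2Z)-2-(bromomethyl)-3-[(4S)-2,2-dimethyl-1,3-dioxolan-4-yl]prop-2-enoate | COC(=O)/C(CBr)=C/[C@H]1COC(C)(C)O1
F4 | step 10 | methyl (3S,4S)-3-[(4S)-2,2-dimethyl-1,3-dioxolan-4-yl]-4-hydroxy-5-[(2R)-5-iodo-2-methyl-3-oxo-2,3-dihydrofuran-2-yl]-2-methylidenepentanoate | COC(=O)C(=C)[C@H]([C@H]1COC(C)(C)O1)[C@@H](O)C[C@@]1(C)OC(I)=CC1=O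
F5 | step 10 | (4S,5S)-4-[(4S)-2,2-dimethyl-1,3-dioxolan-4-yl]-5-{[(2R)-5-iodo-2-methyl-3-oxo-2,3-dihydrofuran-2-yl]methyl}-3-methylideneoxolan-2-one | CC1(C)OC[C@@H](O1)[C@H]1C(=C)C(=O)O[C@H]1C[C@@]1(C)OC(I)=CC1=O
F6 | step 10 | (4R,5S)-4-[(1S)-1,2-dihydroxyethyl]-5-{[(2R)-5-iodo-2-methyl-3-oxo-2,3-dihydrofuran-2-yl]methyl}-3-methylideneoxolan-2-one | OC[C@@H](O)[C@H]1C(=C)C(=O)O[C@H]1C[C@@]1(C)OC(I)=CC1=O
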